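The product you want is complex with three exchanged. Read the runs as a chain of single swaps, each taking up one incoming ligand and freeing one leaving ligand.

| flask | starting complex | incoming ligand | leaving ligand | remark | time |
|---|---|---|---|---|---|
| Friday's | 0.10 M | 0.50 M | 0.10 M | run made earlier |  |
| flask | 0.10 M | 0.500 M | 0.200 M |  | 4.0 min |

Friday's run (percent of the starting complex charged)

| time / s | starting complex / % | complex with one exchanged / % | complex with two exchanged / % |
|---|---|---|---|
| 10.0 | 55.9 | 35.3 | 7.7 |
| 20.0 | 33.4 | 43.1 | 17.8 |
| 50.0 | 8.3 | 31.4 | 32.7 |

(readings scatter by 0.5 percentage points)

- how much starting complex there is at 4.0 min, in percent of the starting complex charged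
- how much complex with one exchanged there is at 4.0 min, in percent of the starting complex charged
- how much complex with two exchanged there is at 4.0 min, in percent of the starting complex charged
- how much complex with three exchanged there is at 4.0 min, in percent of the starting complex charged

- the earlier runs were read with a standard deviation of 0.5 percentage points
- no earlier run changes the charge of leaving ligand; that part of a forecast is a guess

Follow one molecule of starting complex. Take its chance of leaving in each moment as proportional to c(incoming ligand), so the clock that counts is the exposure, the area under c(incoming ligand) against time. Friday's first reading lets you put a number on that chance. Count the percentage missing from the table as complex with three exchanged, and by 10.0 s c(incoming ligand) has fallen to about 0.446 M. The mean of that and the charge gives an exposure of 4.73 M·s. Since 55.9 % of the starting complex survived it, you can read the survival constant, the rate at which the logarithm of a molecule's chance of staying falls per unit of exposure, as 0.123 M⁻¹ s⁻¹.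

My own reckoning for the new flask takes the extra leaving ligand to do nothing, which is a guess. If the chain ends at complex with three exchanged, c(incoming ligand) in the new flask stays at or above 0.200 M, and a starting complex then survives 4.0 min with a chance of about 0.273 % or less. The missing percentage is a different matter. Friday's 27.6 % at 50.0 s counts whatever has passed the second exchange, so I would hold it as a ceiling on complex with three exchanged, not as its amount.

The forecast commits to 0.1 % of starting complex, 1.3 % of complex with one exchanged, 7 % of complex with two exchanged and 91.5 % of complex with three exchanged, on the ground that “The missing percentage gives Mc”.

The flask gives 0.112 % of starting complex, 2.52 % of complex with one exchanged, 10.4 % of complex with two exchanged and 6.63 % of complex with three exchanged.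

    starting complex + incoming ligand → leaving ligand + complex with one exchanged (k = 0.121 M⁻¹ s⁻¹)
    complex with one exchanged + incoming ligand → leaving ligand + complex with two exchanged (k = 0.0845 M⁻¹ s⁻¹)
    complex with two exchanged + incoming ligand → leaving ligand + complex with three exchanged (k = 0.0724 M⁻¹ s⁻¹)
    complex with three exchanged + incoming ligand → leaving ligand + complex with four exchanged (k = 0.158 M⁻¹ s⁻¹)

In this flask complex with four exchanged stands at 80.4 % at 4.0 min, far more than the 6.63 % of complex with three exchanged. The survival constant turns this flask's 0.112 % of starting complex into an exposure of about 55.2 M·s. The neighbour charged with 0.40 M of starting complex keeps 23.0 % of it, which is an exposure of about 11.9 M·s. There incoming ligand is the limiting reagent, down to 0.0127 % of its charge.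

All runs come from a simulation for an exercise; the scatter is artificial.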